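A direct plan would formylate 2,4-dimethoxyphenol A1 ortho to the hydroxyl group to 2-hydroxy-3,5-dimethoxybenzaldehyde A2, mask the phenol as 2-(benzyloxy)-3,5-dimethoxybenzaldehyde A3, condense A3 with docosan-2-one A4 to the enone (E)-1-[2-(benzyloxy)-3,5-dimethoxyphenyl]tricos-1-en-3-one A5, remove the ketone oxygen and finish by hydrogenation.
Its weakest steps would be:
- the removal of the chain carbonyl group, which would take several operations through a hydrazone, add no complexity and compete with conjugate addition and cyclisation at the enone;
- the benzyl protection and its later removal, which would only hide and reveal the phenol;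
- the formylation and crossed aldol chain extension, which would pass through an oxidation level that must be erased again and would need a separately made C22 methyl ketone.

The new route disconnects two bonds on neighbouring ring carbons at once: the C6–alkyl bond and the C1–O bond of the phenol, leading back to 3,5-dimethoxybenzyne, a tricosyl Grignard reagent and an electrophilic oxygen source. The feature exploited is the ortho pair tricosyl/hydroxyl flanked by the C2 methoxy group: in the aryne this methoxy group directs the alkyl nucleophile to the distal carbon and leaves magnesium on the carbon beside it, where borylation and oxidation place the hydroxyl group. One operation therefore delivers the complete substitution pattern with a saturated chain and a free phenol, so no carbonyl removal, no phenol protection and no formylation or aldol chain extension is needed.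

Key step: step 4

Remark: tricosan-1-ol and 1-bromo-3,5-dimethoxybenzene are taken as commercial; the target is achiral, so no stereocentre has to be controlled, and the C23 Grignard reagent is handled warm in THF because of its low solubility.

Step 1
Reactants: 1 1-bromo-3,5-dimethoxybenzene
Product: 2 1-bromo-2-iodo-3,5-dimethoxybenzene
Conditions: NIS (1.05 equiv), TFA (0.1 equiv), MeCN, 0 °C → rt, dark; aq. Na2S2O3; recrystallise
Reagents that add atoms: N-iodosuccinimide, O=C1CCC(=O)N1I
Why: Electrophilic aromatic iodination should occur at C2, which is para to one methoxy group, ortho to the other and less shielded than C4 between the two methoxy groups, so the two halogens end on the future aryne carbons.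

Step 2
Reactants: 3 tricosan-1-ol
Product: 4 1-bromotricosane
Conditions: CBr4 (1.25 equiv), PPh3 (1.3 equiv), CH2Cl2/THF 3:1, 0 → 30 °C; filtration through silica (hexane)
Reagents that add atoms: carbon tetrabromide, BrC(Br)(Br)Br
Why: In the Appel reaction the primary alkoxyphosphonium ion is displaced by bromide in an SN2 step, which is reliable for fatty alcohols and creates no stereocentre.

Step 3
Reactants: 4 1-bromotricosane
Product: 5 tricosylmagnesium bromide (THF solution kept at 45 °C, titrated and used as such)
Conditions: Mg turnings (1.5 equiv), 1,2-dibromoethane (0.05 equiv), THF, 50 °C, slow addition of 4 over 2 h; titration with I2/LiCl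
Reagents that add atoms: magnesium, [Mg]
Why: Grignard formation by insertion of zerovalent magnesium into the primary C–Br bond; slow addition at moderate dilution should keep Wurtz coupling low, and warm THF keeps the long-chain reagent dissolved.

Step 4
Reactants: 2 1-bromo-2-iodo-3,5-dimethoxybenzene; 5 tricosylmagnesium bromide (1.5 equiv)
Product: 10 2,4-dimethoxy-6-tricosylphenol, via 2-bromo-4,6-dimethoxyphenylmagnesium chloride 6 (not isolated), via 3,5-dimethoxybenzyne 7 (not isolated), via 2,4-dimethoxy-6-tricosylphenylmagnesium bromide 8 (not isolated), via dimethyl 2,4-dimethoxy-6-tricosylphenylboronate 9 (not isolated)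
Conditions: 2, iPrMgCl·LiCl (0.98 equiv), THF, −20 °C, 1 h; cannulate into 5 (1.5 equiv), THF, 55–60 °C, 3 h; B(OMe)3 (4 equiv), 0 °C → rt; AcOH, 30% H2O2, 0 °C → rt; aq. Na2S2O3; chromatography
Reagents that add atoms: hydrogen peroxide, OO (phenol oxygen of 10); trimethyl borate, COB(OC)OC (B(OMe)2 group of 9 only); isopropylmagnesium chloride–lithium chloride, CC(C)[Mg]Cl.[Li+].[Cl-] (MgCl of 6 only)
Why: Iodine–magnesium exchange at C2 gives 6, which on warming loses MgBrCl by β-elimination to form aryne 7 in a solution that holds 5 in excess; 5 then adds across the strained triple bond (carbomagnesiation of an aryne), the closest known type being the regioselective addition of organomagnesium and organolithium reagents to 3-alkoxyarynes with electrophilic capture of the ortho-metalated arene. The methoxy group beside the triple bond decides the orientation: its σ-withdrawing C–O bond distorts the aryne so that the distal carbon is the more electrophilic and the less hindered, and the negative charge develops on the proximal carbon, where it is stabilised inductively and by Mg···O chelation. The second methoxy group, meta to the attacked carbon and one carbon further from the triple bond, should exert only a weak bias that does not override the first. Aryl Grignard 8 therefore carries magnesium exactly on the future phenol carbon; trimethyl borate converts it into boronate 9, and H2O2 effects a 1,2-aryl shift from boron to oxygen at that same carbon under mildly acidic conditions that spare the electron-rich phenol. No ring is closed and no stereocentre is formed. The selectivity needed is the orientation of addition and the preference of 7 for 5 over the aryl Grignard reagents 6 and 8, which the inverse addition, the excess of 5 and the two ortho substituents of 6 and 8 should secure; surplus 5 should end as recoverable tricosan-1-ol.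

Compound list
1 | 1-bromo-3,5-dimethoxybenzene | COc1cc(Br)cc(OC)c1 | starting material
2 | 1-bromo-2-iodo-3,5-dimethoxybenzene | COc1cc(OC)c(I)c(Br)c1 | intermediate
3 | tricosan-1-ol | CCCCCCCCCCCCCCCCCCCCCCCO | starting material
4 | 1-bromotricosane | CCCCCCCCCCCCCCCCCCCCCCCBr | intermediate
5 | tricosylmagnesium bromide | CCCCCCCCCCCCCCCCCCCCCCC[Mg]Br | intermediate
6 | 2-bromo-4,6-dimethoxyphenylmagnesium chloride (LiCl complex, drawn without LiCl) | COc1cc(OC)c([Mg]Cl)c(Br)c1 | intermediate
7 | 3,5-dimethoxybenzyne (1,2-didehydro-3,5-dimethoxybenzene) | COC1=CC(OC)=CC#C1 | intermediate
8 | 2,4-dimethoxy-6-tricosylphenylmagnesium bromide | CCCCCCCCCCCCCCCCCCCCCCCc1cc(OC)cc(OC)c1[Mg]Br | intermediate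
9 | dimethyl 2,4-dimethoxy-6-tricosylphenylboronate | CCCCCCCCCCCCCCCCCCCCCCCc1cc(OC)cc(OC)c1B(OC)OC | intermediate
10 | 2,4-dimethoxy-6-tricosylphenol (achiral) | CCCCCCCCCCCCCCCCCCCCCCCc1cc(OC)cc(OC)c1O | target

Total step count: 4. Longest linear sequence: 3 steps (3 → 4 → 5 → 10); the arene branch (1 → 2) joins in step 4.

Steps most likely to fail

Step 4: the aryne may be intercepted by the aryl Grignard reagents instead of the alkyl Grignard reagent (biaryl formation), or the hindered aryl Grignard reagent may be protonated before borylation, so that the C–O bond is not formed. The fallback sets out from 1 and 5 and comes back to the route at 10. A Kumada coupling catalysed by NiCl2(dppp), where dppp is 1,3-bis(diphenylphosphino)propane, in THF at reflux would give 1,3-dimethoxy-5-tricosylbenzene F1. F1 is also the product of protonation of 8, so material from a failed oxygenation could be fed in here. Vilsmeier–Haack formylation with POCl3 and DMF at 0 → 80 °C, para to one methoxy group and ortho to the chain, would give 2,4-dimethoxy-6-tricosylbenzaldehyde F2. Dakin-type Baeyer–Villiger oxidation with mCPBA in CH2Cl2 would give 2,4-dimethoxy-6-tricosylphenyl formate F3, and K2CO3 in MeOH would release the phenol 10.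

Step 3: Wurtz-type homocoupling on the magnesium surface and precipitation of the long-chain reagent may leave a low titre. The fallback sets out from 4 and comes back at 5. Finkelstein exchange with NaI in 2-butanone at reflux would give 1-iodotricosane F4. Iodine–lithium exchange with t-BuLi (2.1 equiv) in Et2O/pentane at −60 °C would give tricosyllithium F5, and transmetalation with MgBr2·OEt2 would deliver 5 without any contact with magnesium metal.

Step 1: iodination may occur between the two methoxy groups or twice, giving isomers that are hard to separate. The fallback sets out from 1 and comes back at 7, bypassing 2. Slow addition of LiTMP (lithium 2,2,6,6-tetramethylpiperidide, 1.1 equiv) to a THF solution of 1 and 5 at −40 → 0 °C would deprotonate 1 between bromine and methoxy to give 2-bromo-4,6-dimethoxyphenyllithium F6. F6 would lose LiBr at once to form the same aryne 7 in the presence of 5, and the sequence would then continue as in step 4.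

Further compounds
F1 | step 4 | 1,3-dimethoxy-5-tricosylbenzene | CCCCCCCCCCCCCCCCCCCCCCCc1cc(OC)cc(OC)c1
F2 | step 4 | 2,4-dimethoxy-6-tricosylbenzaldehyde | CCCCCCCCCCCCCCCCCCCCCCCc1cc(OC)cc(OC)c1C=O
F3 | step 4 | 2,4-dimethoxy-6-tricosylphenyl formate | CCCCCCCCCCCCCCCCCCCCCCCc1cc(OC)cc(OC)c1OC=O
F4 | step 3 | 1-iodotricosane | CCCCCCCCCCCCCCCCCCCCCCCI
F5 | step 3 | tricosyllithium | [Li]CCCCCCCCCCCCCCCCCCCCCCC
F6 | step 1 | 2-bromo-4,6-dimethoxyphenyllithium | [Li]c1c(Br)cc(OC)cc1OC
A1 | direct plan | 2,4-dimethoxyphenol | COc1ccc(O)c(OC)c1
A2 | direct plan | 2-hydroxy-3,5-dimethoxybenzaldehyde | COc1cc(C=O)c(O)c(OC)c1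
A3 | direct plan | 2-(benzyloxy)-3,5-dimethoxybenzaldehyde | COc1cc(C=O)c(OCc2ccccc2)c(OC)c1
A4 | direct plan | docosan-2-one | CCCCCCCCCCCCCCCCCCCCC(C)=O
A5 | direct plan | (E)-1-[2-(benzyloxy)-3,5-dimethoxyphenyl]tricos-1-en-3-one | CCCCCCCCCCCCCCCCCCCCC(=O)/C=C/c1cc(OC)cc(OC)c1OCc1ccccc1
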